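The route rests on cutting the oxolane O1–C2 bond and the C1–C2′ bond that links the C1 methylene to sp2 carbon C2′ of the six-membered dione ring; both bonds sit on the two carbons of a former C1=C2 vinyl group. One palladium-catalysed alkene carboetherification joins an open-chain 1,3-syn diol fragment, free at O5 and silylated at O3, to a 2-bromo vinylogous ester of cyclohexane-1,3-dione, closing the oxolane and setting C2 under control of C3 and C5. The precursor is made by a boron aldol, a chelation-controlled methyl addition and semi-hydrogenation; afterwards only reagent-controlled enolate hydroxylation and fluoride deprotection remain.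

Key step: step 8

Remarks
- Numbering: oxolane O1–C2–C3–C4–C5 with exocyclic methylene C1; dione ring C1′ (ketone), C2′ (bears C1), C3′ (enol carbon) to C6′. The open-chain dodecane numbering C1–C5 maps onto the same atoms.
- Assumption: the target is one enol tautomer of a 2-alkyl-4-hydroxycyclohexane-1,3-dione, so hydroxylation at C6′ of the enol ether followed by loss of the enol ether gives the drawn 3,4-dihydroxy enone (C6′ becomes C4′ of the target name).
- Design choice: O3 is kept as a tert-butyldimethylsilyl ether from before the coupling to the last step. A free C3 hydroxyl is cis to C1 and can reach C3′ of the vinylogous ester through a six-membered addition–elimination, and it would add a second alkoxide to a base-sensitive coupling.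
- The facial senses assigned to the two chiral reagents (steps 1 and 9) are recalled from analogous cases and from a transition-state model; they are not secured for these substrates.

Step 1
Reactants: 1 geranial; 2 4-(trimethylsilyl)but-3-yn-2-one
Product: 4 (5R,6E)-5-hydroxy-7,11-dimethyl-1-(trimethylsilyl)dodeca-6,10-dien-1-yn-3-one, via enol borinate 3 (not isolated)
Conditions: 2, (−)-Ipc2BCl, Et3N, Et2O, −78 → 0 °C; then 1, −78 → −20 °C; H2O2, MeOH, pH 7 buffer
Reagents that add atoms: none
Why: Diisopinocampheylboron-mediated aldol reaction of a methyl ketone, in which the enol borinate adds through a cyclic boron-bound transition state and the pinene-derived ligands are expected to direct it to the Re face of geranial (reagent control, C5 = R), under enolization conditions mild enough for the silylalkyne and the dienal.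

Step 2
Reactants: 4
Product: 6 (3S,5R,6E)-3,7,11-trimethyldodeca-6,10-dien-1-yne-3,5-diol, via silylalkynyl diol 5 (not isolated)
Conditions: MeMgBr (3 equiv), CH2Cl2–Et2O, −78 °C; then MeOH, K2CO3, rt
Reagents that add atoms: methylmagnesium bromide, C[Mg]Br
Why: Chelation-controlled Grignard addition, in which the magnesium C5-alkoxide binds the ketone oxygen in a six-membered half-chair with the alkenyl group equatorial and methyl adds axially to give the 3S carbinol (hydroxyls 1,3-syn along the alkynyl chain), after which methanolic K2CO3 cleaves the C(sp)–Si bond in the same flask.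

Step 3
Reactants: 6
Product: 7 (3S,5R,6E)-3,7,11-trimethyldodeca-1,6,10-triene-3,5-diol
Conditions: H2 (1 atm), Pd on CaCO3 poisoned with Pb(OAc)2, quinoline, EtOAc, rt
Reagents that add atoms: none
Why: Lindlar-type semi-hydrogenation, in which the terminal alkyne takes up one equivalent of H2 on the poisoned palladium surface and the vinyl group formed is released, while the two isolated trisubstituted alkenes and both stereocentres are untouched.

Step 4
Reactants: 7
Product: 8 (3S,5R,6E)-3,5-bis[(tert-butyldimethylsilyl)oxy]-3,7,11-trimethyldodeca-1,6,10-triene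
Conditions: tBuMe2SiOTf (3 equiv), 2,6-lutidine, CH2Cl2, −78 → 0 °C
Reagents that add atoms: tert-butyldimethylsilyl trifluoromethanesulfonate, CC(C)(C)[Si](C)(C)OS(=O)(=O)C(F)(F)F
Why: Silyl triflate with a hindered pyridine base is the standard silylation of hindered alcohols and covers the tertiary O3 together with the secondary O5, since the tertiary hydroxyl cannot be silylated alone.

Step 5
Reactants: 8
Product: 9 (3S,5R,6E)-3-[(tert-butyldimethylsilyl)oxy]-3,7,11-trimethyldodeca-1,6,10-trien-5-ol
Conditions: HF·pyridine, pyridine, THF, 0 °C → rt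
Reagents that add atoms: none
Why: Selective desilylation, in which pyridine-buffered HF cleaves the secondary allylic silyl ether much faster than the tertiary one, and because no alkoxide is formed the remaining silyl group cannot shift from O3 to O5.

Step 6
Reactants: 10 cyclohexane-1,3-dione; 11 2-(trimethylsilyl)ethanol
Product: 12 3-[2-(trimethylsilyl)ethoxy]cyclohex-2-en-1-one
Conditions: PPh3, iPrO2CN=NCO2iPr, THF, 0 °C → rt
Reagents that add atoms: none
Why: Mitsunobu O-alkylation, in which the acidic dione protonates the phosphine–azodicarboxylate adduct and its enolate oxygen displaces the activated primary alcohol, giving the vinylogous ester under neutral conditions that spare the acid-labile β-silylethyl group.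

Step 7
Reactants: 12
Product: 13 2-bromo-3-[2-(trimethylsilyl)ethoxy]cyclohex-2-en-1-one
Conditions: NBS, CH2Cl2, 0 °C
Reagents that add atoms: N-bromosuccinimide, BrN1C(=O)CCC1=O
Why: Electrophilic α-bromination of a vinylogous ester, in which the donor-activated C2 attacks NBS and loses its proton to restore the enone, a standard entry to 2-bromo-3-alkoxycyclohexenones that leaves the C–Si bond alone.

Step 8
Reactants: 9 (3S,5R,6E)-3-[(tert-butyldimethylsilyl)oxy]-3,7,11-trimethyldodeca-1,6,10-trien-5-ol; 13 2-bromo-3-[2-(trimethylsilyl)ethoxy]cyclohex-2-en-1-one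
Product: 14 2-{[(2S,3S,5R)-3-[(tert-butyldimethylsilyl)oxy]-5-[(1E)-2,6-dimethylhepta-1,5-dien-1-yl]-3-methyloxolan-2-yl]methyl}-3-[2-(trimethylsilyl)ethoxy]cyclohex-2-en-1-one
Conditions: 13 (1.3 equiv), Pd2(dba)3 (2.5 mol %), bis[2-(diphenylphosphino)phenyl] ether (6 mol %), NaOtBu (1.5 equiv), THF, 65 °C
Reagents that add atoms: none
Why: Zerovalent palladium inserts into the C2′–Br bond of 13, the sodium C5-alkoxide of 9 replaces bromide on the alkenylpalladium species, the C1=C2 vinyl group inserts syn into the Pd–O bond, and C(sp3)–C(sp2) reductive elimination then forms C1–C2′, so O1–C2 and C1–C2′ arise in one catalytic cycle. The closest known reaction is the palladium-catalysed carboetherification of γ-hydroxy alkenes with aryl and alkenyl bromides, here run with an α-bromo vinylogous ester as the alkenyl bromide. The oxolane closes in the 5-exo-trig mode (O5 onto the internal alkene carbon C2), the only closure open to this alkoxide, because the two trisubstituted alkenes are not placed for insertion. The new stereocentre C2 is set by the substrate: in the ordered insertion transition state the C5 alkenyl group and the C3 methyl group, which are cis to each other in the syn-diol derivative, both lie pseudoequatorial with C3–OSi pseudoaxial, which places C1 trans to both and gives the 2S, 2,5-trans ring. The step needs reductive elimination to outrun β-hydride loss and needs the base-labile bromide to survive; the wide-bite-angle diphosphine favours reductive elimination, and silylation of O3 leaves a single alkoxide, so only a small excess of NaOtBu is present and the product carries no alkoxide that could attack its own C3′.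

Step 9
Reactants: 14
Product: 16 (6S)-2-{[(2S,3S,5R)-3-[(tert-butyldimethylsilyl)oxy]-5-[(1E)-2,6-dimethylhepta-1,5-dien-1-yl]-3-methyloxolan-2-yl]methyl}-6-hydroxy-3-[2-(trimethylsilyl)ethoxy]cyclohex-2-en-1-one, via lithium enolate 15 (not isolated)
Conditions: LiN(iPr)2, THF, −78 °C; then (−)-(camphorsulfonyl)oxaziridine, −78 → −40 °C; aq. NH4Cl
Reagents that add atoms: (−)-(camphorsulfonyl)oxaziridine, CC1(C)[C@H]2CC[C@@]13CS(=O)(=O)N4O[C@]34C2
Why: N-Sulfonyloxaziridine enolate hydroxylation (Davis oxidation), in which LiN(iPr)2 removes the kinetic α′ proton at C6′ of the vinylogous ester and the enantiopure oxaziridine is expected, on the open transition-state model with O–Li turned away from the camphor skeleton, to deliver oxygen to the Si face of C6′ (reagent control, 6′S), the alkenes and silyl ethers being inert to this oxidant.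

Step 10
Reactants: 16
Product: 18 (4S)-2-{[(2S,3S,5R)-5-[(1E)-2,6-dimethylhepta-1,5-dien-1-yl]-3-hydroxy-3-methyloxolan-2-yl]methyl}-3,4-dihydroxycyclohex-2-en-1-one (CNP0194047.1), via silyl ether enolate 17 (not isolated)
Conditions: Bu4NF (excess), THF, 0 °C → rt, then 45 °C; aq. NaH2PO4
Reagents that add atoms: none
Why: Fluoride-induced β-elimination of the 2-(trimethylsilyl)ethyl group (as for silylethyl esters) first releases the 1,3-dione as its unreactive enolate, the hindered tertiary silyl ether is then cleaved on warming, and buffered work-up lets the 4-hydroxy-1,3-dione settle into the drawn enol tautomer without touching a stereocentre.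

Compound list
1 | geranial, (2E)-3,7-dimethylocta-2,6-dienal | CC(C)=CCC/C(C)=C/C=O | starting material
2 | 4-(trimethylsilyl)but-3-yn-2-one | CC(=O)C#C[Si](C)(C)C | starting material
3 | 2-{[bis(isopinocampheyl)boranyl]oxy}-4-(trimethylsilyl)but-1-en-3-yne, enol borinate of 2 with the isopinocampheyl groups of (−)-Ipc2BCl | C=C(OB([C@@H]1C[C@@H]2C[C@H]([C@H]1C)C2(C)C)[C@@H]1C[C@@H]2C[C@H]([C@H]1C)C2(C)C)C#C[Si](C)(C)C | intermediate
4 | (5R,6E)-5-hydroxy-7,11-dimethyl-1-(trimethylsilyl)dodeca-6,10-dien-1-yn-3-one | CC(C)=CCC/C(C)=C/[C@H](O)CC(=O)C#C[Si](C)(C)C | intermediate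
5 | (3S,5R,6E)-3,7,11-trimethyl-1-(trimethylsilyl)dodeca-6,10-dien-1-yne-3,5-diol (formed as its magnesium alkoxide) | CC(C)=CCC/C(C)=C/[C@H](O)C[C@](C)(O)C#C[Si](C)(C)C | intermediate
6 | (3S,5R,6E)-3,7,11-trimethyldodeca-6,10-dien-1-yne-3,5-diol | CC(C)=CCC/C(C)=C/[C@H](O)C[C@](C)(O)C#C | intermediate
7 | (3S,5R,6E)-3,7,11-trimethyldodeca-1,6,10-triene-3,5-diol | CC(C)=CCC/C(C)=C/[C@H](O)C[C@](C)(O)C=C | intermediate
8 | (3S,5R,6E)-3,5-bis[(tert-butyldimethylsilyl)oxy]-3,7,11-trimethyldodeca-1,6,10-triene | CC(C)=CCC/C(C)=C/[C@H](O[Si](C)(C)C(C)(C)C)C[C@](C)(O[Si](C)(C)C(C)(C)C)C=C | intermediate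
9 | (3S,5R,6E)-3-[(tert-butyldimethylsilyl)oxy]-3,7,11-trimethyldodeca-1,6,10-trien-5-ol | CC(C)=CCC/C(C)=C/[C@H](O)C[C@](C)(O[Si](C)(C)C(C)(C)C)C=C | intermediate
10 | cyclohexane-1,3-dione | O=C1CCCC(=O)C1 | starting material
11 | 2-(trimethylsilyl)ethanol | C[Si](C)(C)CCO | starting material
12 | 3-[2-(trimethylsilyl)ethoxy]cyclohex-2-en-1-one | C[Si](C)(C)CCOC1=CC(=O)CCC1 | intermediate
13 | 2-bromo-3-[2-(trimethylsilyl)ethoxy]cyclohex-2-en-1-one | C[Si](C)(C)CCOC1=C(Br)C(=O)CCC1 | intermediate
14 | 2-{[(2S,3S,5R)-3-[(tert-butyldimethylsilyl)oxy]-5-[(1E)-2,6-dimethylhepta-1,5-dien-1-yl]-3-methyloxolan-2-yl]methyl}-3-[2-(trimethylsilyl)ethoxy]cyclohex-2-en-1-one | CC(C)=CCC/C(C)=C/[C@H]1C[C@](C)(O[Si](C)(C)C(C)(C)C)[C@H](CC2=C(OCC[Si](C)(C)C)CCCC2=O)O1 | intermediate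
15 | lithium α′-enolate of 14 (C1′(OLi)=C6′ cross-conjugated dienolate) | CC(C)=CCC/C(C)=C/[C@H]1C[C@](C)(O[Si](C)(C)C(C)(C)C)[C@H](CC2=C(OCC[Si](C)(C)C)CCC=C2O[Li])O1 | intermediate
16 | (6S)-2-{[(2S,3S,5R)-3-[(tert-butyldimethylsilyl)oxy]-5-[(1E)-2,6-dimethylhepta-1,5-dien-1-yl]-3-methyloxolan-2-yl]methyl}-6-hydroxy-3-[2-(trimethylsilyl)ethoxy]cyclohex-2-en-1-one | CC(C)=CCC/C(C)=C/[C@H]1C[C@](C)(O[Si](C)(C)C(C)(C)C)[C@H](CC2=C(OCC[Si](C)(C)C)CC[C@H](O)C2=O)O1 | intermediate
17 | tetrabutylammonium enolate of (4S)-2-{[(2S,3S,5R)-3-[(tert-butyldimethylsilyl)oxy]-5-[(1E)-2,6-dimethylhepta-1,5-dien-1-yl]-3-methyloxolan-2-yl]methyl}-3,4-dihydroxycyclohex-2-en-1-one | CC(C)=CCC/C(C)=C/[C@H]1C[C@](C)(O[Si](C)(C)C(C)(C)C)[C@H](CC2=C([O-])[C@@H](O)CCC2=O)O1.CCCC[N+](CCCC)(CCCC)CCCC | intermediate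
18 | (4S)-2-{[(2S,3S,5R)-5-[(1E)-2,6-dimethylhepta-1,5-dien-1-yl]-3-hydroxy-3-methyloxolan-2-yl]methyl}-3,4-dihydroxycyclohex-2-en-1-one (CNP0194047.1) | CC(C)=CCC/C(C)=C/[C@H]1C[C@](C)(O)[C@H](CC2=C(O)[C@@H](O)CCC2=O)O1 | target

Total step count: 10. Longest linear sequence: 8 (steps 1–5, 8, 9, 10); steps 6 and 7 form the two-step side branch.

Steps most likely to fail

1. Step 8 (key step). Three processes may go wrong:
   - The bromo vinylogous ester may be consumed by base before it couples, through α′-deprotonation with self-condensation or through alkoxide addition–elimination at C3′.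
   - The palladium C5-alkoxide may lose a β-hydride (oxidising the allylic alcohol), or the alkenylpalladium species may add to the vinyl group in a Heck manner instead of inserting into Pd–O.
   - Under NaOtBu the silyl group may shuttle reversibly between O3 and O5, lowering the concentration of the reacting alkoxide.

   Fallback (stepwise, no strong base, no palladium): the route leaves from 9. Mukaiyama-type aerobic oxidative cyclization (Co(modp)2 as a divalent cobalt catalyst, O2, tBuOOH, iPrOH, 55 °C) closes the 2,5-trans oxolane and gives [(2S,3S,5R)-3-[(tert-butyldimethylsilyl)oxy]-5-[(1E)-2,6-dimethylhepta-1,5-dien-1-yl]-3-methyloxolan-2-yl]methanol F1. Dess–Martin periodinane (NaHCO3, CH2Cl2) gives the corresponding oxolane-2-carbaldehyde F2. Three-component reductive alkylation of 10 with F2 (Hantzsch ester, L-proline cat., CH2Cl2, rt) forms C1–C2′ and gives the 2-alkyl-3-hydroxycyclohex-2-en-1-one F3. Mitsunobu O-alkylation of this symmetric dione with 11 (PPh3, iPrO2CN=NCO2iPr) returns to the route at 14.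

2. Step 9. The oxaziridine may discriminate poorly between the two faces of a trisubstituted cyclic enolate (or prefer the face opposite to the one assumed), giving a mixture of C6′ epimers that later steps cannot separate.

   Fallback (separation instead of reagent control): the route leaves from 14. Hydroxylation without facial control (LiN(iPr)2, then racemic 2-(phenylsulfonyl)-3-phenyloxaziridine) gives 16 together with its (6R)-epimer F4. A lipase (Candida antarctica lipase B, vinyl acetate, tBuOMe) should, by the usual lipase preference for secondary alcohols, acylate only the 6′R carbinol, giving the (6R)-acetate F5. Chromatography removes F5 and returns to the route at epimerically pure 16.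

3. Step 1. Enantiofacial discrimination by the diisopinocampheylboron enolate of a methyl ketone may be incomplete, which would lower the enantiomeric purity of every later compound. Triethylamine may also add to the ynone during enolization.

   Fallback (auxiliary control with a separable diastereomer): the route leaves from 1. Titanium-mediated acetate aldol with (4S)-3-acetyl-4-(propan-2-yl)-1,3-thiazolidine-2-thione (TiCl4, iPr2NEt, CH2Cl2, −78 °C) gives, after chromatographic removal of the minor diastereomer, the (3R)-aldol imide F6. MeNHOMe·HCl and imidazole displace the auxiliary to give the Weinreb amide F7. Excess LiC≡CSiMe3 (THF, −78 °C) returns to the route at 4.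

Further compounds
F1 | step 8 | [(2S,3S,5R)-3-[(tert-butyldimethylsilyl)oxy]-5-[(1E)-2,6-dimethylhepta-1,5-dien-1-yl]-3-methyloxolan-2-yl]methanol | CC(C)=CCC/C(C)=C/[C@H]1C[C@](C)(O[Si](C)(C)C(C)(C)C)[C@H](CO)O1
F2 | step 8 | (2R,3S,5R)-3-[(tert-butyldimethylsilyl)oxy]-5-[(1E)-2,6-dimethylhepta-1,5-dien-1-yl]-3-methyloxolane-2-carbaldehyde | CC(C)=CCC/C(C)=C/[C@H]1C[C@](C)(O[Si](C)(C)C(C)(C)C)[C@H](C=O)O1
F3 | step 8 | 2-{[(2S,3S,5R)-3-[(tert-butyldimethylsilyl)oxy]-5-[(1E)-2,6-dimethylhepta-1,5-dien-1-yl]-3-methyloxolan-2-yl]methyl}-3-hydroxycyclohex-2-en-1-one | CC(C)=CCC/C(C)=C/[C@H]1C[C@](C)(O[Si](C)(C)C(C)(C)C)[C@H](CC2=C(O)CCCC2=O)O1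
F4 | step 9 | (6R)-2-{[(2S,3S,5R)-3-[(tert-butyldimethylsilyl)oxy]-5-[(1E)-2,6-dimethylhepta-1,5-dien-1-yl]-3-methyloxolan-2-yl]methyl}-6-hydroxy-3-[2-(trimethylsilyl)ethoxy]cyclohex-2-en-1-one | CC(C)=CCC/C(C)=C/[C@H]1C[C@](C)(O[Si](C)(C)C(C)(C)C)[C@H](CC2=C(OCC[Si](C)(C)C)CC[C@@H](O)C2=O)O1
F5 | step 9 | (1R)-3-{[(2S,3S,5R)-3-[(tert-butyldimethylsilyl)oxy]-5-[(1E)-2,6-dimethylhepta-1,5-dien-1-yl]-3-methyloxolan-2-yl]methyl}-2-oxo-4-[2-(trimethylsilyl)ethoxy]cyclohex-3-en-1-yl acetate | CC(C)=CCC/C(C)=C/[C@H]1C[C@](C)(O[Si](C)(C)C(C)(C)C)[C@H](CC2=C(OCC[Si](C)(C)C)CC[C@@H](OC(C)=O)C2=O)O1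
F6 | step 1 | (4S)-3-[(3R,4E)-3-hydroxy-5,9-dimethyldeca-4,8-dienoyl]-4-(propan-2-yl)-1,3-thiazolidine-2-thione | CC(C)=CCC/C(C)=C/[C@H](O)CC(=O)N1[C@@H](C(C)C)CSC1=S
F7 | step 1 | (3R,4E)-3-hydroxy-N-methoxy-N,5,9-trimethyldeca-4,8-dienamide | CC(C)=CCC/C(C)=C/[C@H](O)CC(=O)N(C)OC
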